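The cyclohexenone ring is traced back to the bromobenzene-derived cis-diol, whose carbinol carbons become C4 and C5. Everything rests on forming the C6–C1'' and C1–O bonds in one radical operation: a 2-iodoacetal on the C5 oxygen gives a primary radical that closes 5-exo onto C6 of the C6=C1–C2=C3 diene, and TEMPO caps the allylic radical at C1. This exploits two features of the six-membered ring: the C6 side chain is cis to the C5 hydroxyl, and C1 is oxygenated. The new cis-fused tetrahydrofuran acetal ring is the masked CH2–CHO of the enoic acid chain. The precursor is the C4-O-silylated, C5-O-(1-ethoxy-2-iodoethyl) ether of the diol.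

Key step: step 3

Remark on numbering: ring carbons are numbered as in the target (C1 carbonyl carbon, C2 heptenyl-bearing, C3 hydroxymethyl-bearing, C4 and C5 carbinols, C6 butenoic-acid-bearing); C1'' and C2'' are the CH2 and the acetal carbon of the tether.

Remark on stereochemistry: the target is all-cis at C4–O, C5–O and C6–C; C4 and C5 carry the unchanged configuration of diol 1, and the side-chain carbinol is R, as delivered by (R)-propylene oxide.

Remark on precursor design: the radical precursor carries a primary iodide (from N-iodosuccinimide) instead of a bromide. Halogen abstraction by the stannyl radical should then outpace both its capture by the nitroxide and attack on the C3 vinyl bromide. The C4 TBS ether and the skeleton are kept.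

Assumptions: the acetal carbon C2'' is carried as a mixture of epimers from 3 to 19 (left undefined in the SMILES) and is removed in step 13; compounds 8 and 11 are taken as purchasable.

Step 1
Reactants: 1 (1S,2S)-3-bromocyclohexa-3,5-diene-1,2-diol; 2 ethyl vinyl ether
Product: 3 (1S,6S)-2-bromo-6-(1-ethoxy-2-iodoethoxy)cyclohexa-2,4-dien-1-ol (acetal epimers)
Conditions: NIS (1.0 equiv), 2 (3 equiv), THF/CH2Cl2, −78 → −30 °C
Reagents that add atoms: N-iodosuccinimide, O=C1CCC(=O)N1I
Why: Haloacetalisation (iodoetherification of the enol ether): NIS iodinates the vinyl ether, by far the most electron-rich alkene present, and the oxocarbenium ion should be captured by the C5 hydroxyl, which is less hindered and less inductively deactivated than the C4 hydroxyl next to the C3–Br carbon; no ring stereocentre is touched.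

Step 2
Reactants: 3 (1S,6S)-2-bromo-6-(1-ethoxy-2-iodoethoxy)cyclohexa-2,4-dien-1-ol
Product: 4 tert-butyl{[(1S,6S)-2-bromo-6-(1-ethoxy-2-iodoethoxy)cyclohexa-2,4-dien-1-yl]oxy}dimethylsilane (acetal epimers)
Conditions: TBSOTf, 2,6-lutidine, CH2Cl2, −78 °C
Reagents that add atoms: tert-butyldimethylsilyl triflate, CC(C)(C)[Si](C)(C)OS(=O)(=O)C(F)(F)F
Why: Silyl triflate silylation of a hindered secondary alcohol at low temperature; the β-iodo acetal is deactivated towards Lewis-acid ionisation and the lutidine buffer keeps the acid-labile diene intact.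

Step 3
Reactants: 4 tert-butyl{[(1S,6S)-2-bromo-6-(1-ethoxy-2-iodoethoxy)cyclohexa-2,4-dien-1-yl]oxy}dimethylsilane; 5 TEMPO
Product: 6 (3aR,4S,7S,7aS)-6-bromo-7-[(tert-butyldimethylsilyl)oxy]-2-ethoxy-4-[(2,2,6,6-tetramethylpiperidin-1-yl)oxy]-2,3,3a,4,7,7a-hexahydro-1-benzofuran (C2 epimers)
Conditions: Bu3SnH (1.5 equiv) and TEMPO (3 equiv), both by syringe pump, PhH (0.01 M), 75 °C
Reagents that add atoms: none
Why: Hydrogen abstraction from Bu3SnH by TEMPO gives Bu3Sn•, which removes iodine from the primary C–I bond much faster than bromine from the C3 vinyl bromide; the C1'' radical adds to C6, the terminus of the C6=C1–C2=C3 diene, and the delocalised C1–C2–C3 radical couples with the persistent nitroxide at C1. The closest known reaction type is the Ueno–Stork haloacetal cyclisation run with tin hydride and TEMPO, so that the cyclised radical is oxygenated instead of reduced. The tetrahydrofuran acetal ring closes in the 5-exo-trig mode. C6 is set by the tether: the new five-membered ring shares the C5–C6 bond with the carbocycle and cannot be trans-fused, so the C6–C1'' bond forms syn to the C5–O bond; C1 should take the nitroxide on the convex face anti to the new ring, and its configuration is erased in step 4. The step needs coupling at C1 and not at C3, which the substrate should secure because C3 is fully substituted and flanked by bromine and the C4 silyl ether, and because a C3 adduct would be a geminal bromo alkoxyamine whose weak C–O bond re-homolyses, whereas the C1 adduct keeps the C2=C3 vinyl bromide. It also needs ring closure to outrun nitroxide capture of the open-chain radical, for which the activated diene acceptor and a low stationary TEMPO concentration at high dilution are relied on.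

Step 4
Reactants: 6 (3aR,4S,7S,7aS)-6-bromo-7-[(tert-butyldimethylsilyl)oxy]-2-ethoxy-4-[(2,2,6,6-tetramethylpiperidin-1-yl)oxy]-2,3,3a,4,7,7a-hexahydro-1-benzofuran
Product: 7 (3aR,7S,7aS)-6-bromo-7-[(tert-butyldimethylsilyl)oxy]-2-ethoxy-3,3a,7,7a-tetrahydro-1-benzofuran-4(2H)-one (C2 epimers)
Conditions: mCPBA (1.5 equiv), NaHCO3, CH2Cl2, 0 °C → rt
Reagents that add atoms: none
Why: Oxidative N–O cleavage of a secondary alkoxyamine: the peracid oxidises nitrogen and the N-oxide collapses by Cope-type syn-elimination of the C1–H to the C1 ketone and the hydroxylamine, giving the β-bromo enone directly while the cis ring fusion holds C6.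

Step 5
Reactants: 7 (3aR,7S,7aS)-6-bromo-7-[(tert-butyldimethylsilyl)oxy]-2-ethoxy-3,3a,7,7a-tetrahydro-1-benzofuran-4(2H)-one; 8 (tributylstannyl)methanol
Product: 9 (3aR,7R,7aS)-7-[(tert-butyldimethylsilyl)oxy]-2-ethoxy-6-(hydroxymethyl)-3,3a,7,7a-tetrahydro-1-benzofuran-4(2H)-one (C2 epimers)
Conditions: Pd(PPh3)4 (5 mol %), 1,4-dioxane, 85 °C
Reagents that add atoms: none
Why: Stille hydroxymethylation: the β-bromo enone is a vinylogous acyl bromide that undergoes oxidative addition readily, and the stannylmethanol transfers CH2OH under neutral conditions that leave the β-alkoxy ketone, the acetal and the silyl ether untouched.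

Step 6
Reactants: 9 (3aR,7R,7aS)-7-[(tert-butyldimethylsilyl)oxy]-2-ethoxy-6-(hydroxymethyl)-3,3a,7,7a-tetrahydro-1-benzofuran-4(2H)-one
Product: 10 (3aR,7R,7aS)-7-[(tert-butyldimethylsilyl)oxy]-2-ethoxy-6-(hydroxymethyl)-5-iodo-3,3a,7,7a-tetrahydro-1-benzofuran-4(2H)-one (C2 epimers)
Conditions: I2 (2.5 equiv), pyridine/CH2Cl2 (1:1), DMAP (0.2 equiv), 0 °C → rt
Reagents that add atoms: iodine, II
Why: Amine-catalysed α-iodination of an enone (Baylis–Hillman-type conjugate addition of the amine at C3, iodination of the enolate at C2, elimination), known for 3-alkylcyclohex-2-enones; the weakly basic medium should not open the ring-fused β-alkoxy ketone.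

Step 7
Reactants: 11 (4-bromobut-1-yn-1-yl)trimethylsilane; 12 (R)-propylene oxide
Product: 15 (2R)-hept-6-yn-2-ol, via butynylmagnesium bromide 13 (not isolated), via bromomagnesium alkoxide 14 (not isolated)
Conditions: Mg, THF, rt → 40 °C; CuI (10 mol %), 12, −40 → 0 °C; then MeOH, K2CO3 (0.3 equiv), rt
Reagents that add atoms: none
Why: Copper-catalysed Grignard opening of a terminal epoxide at its CH2 carbon leaves the C–O bond of the stereocentre intact, so the (R)-epoxide gives the (R)-carbinol; methanolic carbonate then cleaves the alkynyl C–Si bond.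

Step 8
Reactants: 15 (2R)-hept-6-yn-2-ol
Product: 16 (2R)-hept-6-yn-2-yl acetate
Conditions: Ac2O, pyridine, DMAP (cat.), CH2Cl2, 0 °C → rt
Reagents that add atoms: acetic anhydride, CC(=O)OC(C)=O
Why: DMAP-catalysed acylation of a secondary alcohol; the C–O bond is not broken, so the configuration is retained.

Step 9
Reactants: 16 (2R)-hept-6-yn-2-yl acetate
Product: 17 (2R,6E)-7-(tributylstannyl)hept-6-en-2-yl acetate
Conditions: Bu3SnH, Pd2(dba)3 (1 mol %), Cy3P·HBF4 (4 mol %), i-Pr2NEt (10 mol %), CH2Cl2, 0 °C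
Reagents that add atoms: tributyltin hydride, CCCC[SnH](CCCC)CCCC
Why: Palladium-catalysed syn-hydrostannation of a terminal alkyne; the bulky trialkylphosphine directs tin to the terminal carbon and the syn addition fixes the E geometry, while the remote acetate is inert.

Step 10
Reactants: 10 (3aR,7R,7aS)-7-[(tert-butyldimethylsilyl)oxy]-2-ethoxy-6-(hydroxymethyl)-5-iodo-3,3a,7,7a-tetrahydro-1-benzofuran-4(2H)-one; 17 (2R,6E)-7-(tributylstannyl)hept-6-en-2-yl acetate
Product: 18 (2R,6E)-7-[(3aR,7R,7aS)-7-[(tert-butyldimethylsilyl)oxy]-2-ethoxy-6-(hydroxymethyl)-4-oxo-2,3,3a,4,7,7a-hexahydro-1-benzofuran-5-yl]hept-6-en-2-yl acetate (C2 epimers)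
Conditions: Pd2(dba)3 (5 mol %), AsPh3 (20 mol %), CuI (10 mol %), NMP, rt → 45 °C
Reagents that add atoms: none
Why: Stille coupling of an α-iodo enone with an (E)-alkenylstannane using the arsine/copper(I) co-catalyst system proceeds near room temperature without base and with retention of alkene geometry, so the acetate, the acetal and C6 are preserved.

Step 11
Reactants: 18 (2R,6E)-7-[(3aR,7R,7aS)-7-[(tert-butyldimethylsilyl)oxy]-2-ethoxy-6-(hydroxymethyl)-4-oxo-2,3,3a,4,7,7a-hexahydro-1-benzofuran-5-yl]hept-6-en-2-yl acetate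
Product: 19 (2R,6E)-7-[(3aR,7R,7aS)-7-[(tert-butyldimethylsilyl)oxy]-2-hydroxy-6-(hydroxymethyl)-4-oxo-2,3,3a,4,7,7a-hexahydro-1-benzofuran-5-yl]hept-6-en-2-yl acetate (lactol anomers)
Conditions: AcOH/THF/H2O (3:1:1), 40 °C
Reagents that add atoms: water, O
Why: Acid hydrolysis of a 2-alkoxytetrahydrofuran acetal of the 2-deoxyfuranoside type is fast in aqueous acetic acid, under which the secondary TBS ether, the acetate and the dienone should persist; C6 stays locked in the cis-fused lactol.

Step 12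
Reactants: 20 tert-butyl 2-bromopropanoate
Product: 22 tert-butyl 2-(triphenylphosphoranylidene)propanoate, via phosphonium bromide 21 (not isolated)
Conditions: PPh3, MeCN, 60 °C; then CH2Cl2, 1 M aq NaOH, 0 °C
Reagents that add atoms: triphenylphosphine, c1ccc(cc1)P(c1ccccc1)c1ccccc1
Why: SN2 alkylation of the phosphine by the α-bromo ester followed by deprotonation of the phosphonium salt gives the stabilised Wittig ylide.

Step 13
Reactants: 19 (2R,6E)-7-[(3aR,7R,7aS)-7-[(tert-butyldimethylsilyl)oxy]-2-hydroxy-6-(hydroxymethyl)-4-oxo-2,3,3a,4,7,7a-hexahydro-1-benzofuran-5-yl]hept-6-en-2-yl acetate; 22 tert-butyl 2-(triphenylphosphoranylidene)propanoate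
Product: 23 tert-butyl (2E)-4-[(1R,5R,6S)-3-[(1E,6R)-6-acetoxyhept-1-en-1-yl]-5-[(tert-butyldimethylsilyl)oxy]-6-hydroxy-4-(hydroxymethyl)-2-oxocyclohex-3-en-1-yl]-2-methylbut-2-enoate
Conditions: 22 (2 equiv), PhMe, 60 °C
Reagents that add atoms: none
Why: Wittig olefination of the lactol through its open hydroxy-aldehyde form with a stabilised α-methyl ylide should give the (E)-trisubstituted enoate and release the C5 hydroxyl; the hindered conjugated C1 ketone does not react, and the weakly basic ylide should not epimerise C6 or eliminate the C5 hydroxyl.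

Step 14
Reactants: 23 tert-butyl (2E)-4-[(1R,5R,6S)-3-[(1E,6R)-6-acetoxyhept-1-en-1-yl]-5-[(tert-butyldimethylsilyl)oxy]-6-hydroxy-4-(hydroxymethyl)-2-oxocyclohex-3-en-1-yl]-2-methylbut-2-enoate
Product: 24 pestallic acid J
Conditions: TFA/CH2Cl2/H2O (10:10:1), 0 °C → rt; toluene azeotrope
Reagents that add atoms: none
Why: Acidolysis: TFA cleaves the tert-butyl ester with loss of isobutene and, with water, the secondary TBS ether, while the secondary acetate is stable to acid and polyhydroxycyclohexenones of this type are routinely unmasked under aqueous acid.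

Compound list
1 | (1S,2S)-3-bromocyclohexa-3,5-diene-1,2-diol | BrC1=CC=C[C@H](O)[C@@H]1O | starting material
2 | ethyl vinyl ether | C=COCC | starting material
3 | (1S,6S)-2-bromo-6-(1-ethoxy-2-iodoethoxy)cyclohexa-2,4-dien-1-ol (acetal epimers) | BrC1=CC=C[C@H](OC(CI)OCC)[C@@H]1O | intermediate
4 | tert-butyl{[(1S,6S)-2-bromo-6-(1-ethoxy-2-iodoethoxy)cyclohexa-2,4-dien-1-yl]oxy}dimethylsilane (acetal epimers) | BrC1=CC=C[C@H](OC(CI)OCC)[C@@H]1O[Si](C)(C)C(C)(C)C | intermediate
5 | TEMPO (2,2,6,6-tetramethylpiperidin-1-oxyl) | CC1(C)CCCC(C)(C)N1[O] | starting material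
6 | (3aR,4S,7S,7aS)-6-bromo-7-[(tert-butyldimethylsilyl)oxy]-2-ethoxy-4-[(2,2,6,6-tetramethylpiperidin-1-yl)oxy]-2,3,3a,4,7,7a-hexahydro-1-benzofuran (C2 epimers) | CCOC1C[C@@H]2[C@H](O1)[C@H](O[Si](C)(C)C(C)(C)C)C(Br)=C[C@H]2ON1C(C)(C)CCCC1(C)C | intermediate
7 | (3aR,7S,7aS)-6-bromo-7-[(tert-butyldimethylsilyl)oxy]-2-ethoxy-3,3a,7,7a-tetrahydro-1-benzofuran-4(2H)-one (C2 epimers) | CCOC1C[C@@H]2[C@H](O1)[C@H](O[Si](C)(C)C(C)(C)C)C(Br)=CC2=O | intermediate
8 | (tributylstannyl)methanol | OC[Sn](CCCC)(CCCC)CCCC | starting material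
9 | (3aR,7R,7aS)-7-[(tert-butyldimethylsilyl)oxy]-2-ethoxy-6-(hydroxymethyl)-3,3a,7,7a-tetrahydro-1-benzofuran-4(2H)-one (C2 epimers) | CCOC1C[C@@H]2[C@H](O1)[C@H](O[Si](C)(C)C(C)(C)C)C(CO)=CC2=O | intermediate
10 | (3aR,7R,7aS)-7-[(tert-butyldimethylsilyl)oxy]-2-ethoxy-6-(hydroxymethyl)-5-iodo-3,3a,7,7a-tetrahydro-1-benzofuran-4(2H)-one (C2 epimers) | CCOC1C[C@@H]2[C@H](O1)[C@H](O[Si](C)(C)C(C)(C)C)C(CO)=C(I)C2=O | intermediate
11 | (4-bromobut-1-yn-1-yl)trimethylsilane | C[Si](C)(C)C#CCCBr | starting material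
12 | (R)-propylene oxide | C[C@@H]1CO1 | starting material
13 | [4-(trimethylsilyl)but-3-yn-1-yl]magnesium bromide | C[Si](C)(C)C#CCC[Mg]Br | intermediate
14 | bromomagnesium (2R)-7-(trimethylsilyl)hept-6-yn-2-olate | C[C@@H](O[Mg]Br)CCCC#C[Si](C)(C)C | intermediate
15 | (2R)-hept-6-yn-2-ol | C[C@@H](O)CCCC#C | intermediate
16 | (2R)-hept-6-yn-2-yl acetate | CC(=O)O[C@H](C)CCCC#C | intermediate
17 | (2R,6E)-7-(tributylstannyl)hept-6-en-2-yl acetate | CC(=O)O[C@H](C)CCC/C=C/[Sn](CCCC)(CCCC)CCCC | intermediate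
18 | (2R,6E)-7-[(3aR,7R,7aS)-7-[(tert-butyldimethylsilyl)oxy]-2-ethoxy-6-(hydroxymethyl)-4-oxo-2,3,3a,4,7,7a-hexahydro-1-benzofuran-5-yl]hept-6-en-2-yl acetate (C2 epimers) | CCOC1C[C@@H]2[C@H](O1)[C@H](O[Si](C)(C)C(C)(C)C)C(CO)=C(/C=C/CCC[C@@H](C)OC(C)=O)C2=O | intermediate
19 | (2R,6E)-7-[(3aR,7R,7aS)-7-[(tert-butyldimethylsilyl)oxy]-2-hydroxy-6-(hydroxymethyl)-4-oxo-2,3,3a,4,7,7a-hexahydro-1-benzofuran-5-yl]hept-6-en-2-yl acetate (lactol anomers) | OC1C[C@@H]2[C@H](O1)[C@H](O[Si](C)(C)C(C)(C)C)C(CO)=C(/C=C/CCC[C@@H](C)OC(C)=O)C2=O | intermediate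
20 | tert-butyl 2-bromopropanoate | CC(Br)C(=O)OC(C)(C)C | starting material
21 | (1-tert-butoxy-1-oxopropan-2-yl)triphenylphosphonium bromide | CC(C(=O)OC(C)(C)C)[P+](c1ccccc1)(c1ccccc1)c1ccccc1.[Br-] | intermediate
22 | tert-butyl 2-(triphenylphosphoranylidene)propanoate | CC(=P(c1ccccc1)(c1ccccc1)c1ccccc1)C(=O)OC(C)(C)C | intermediate
23 | tert-butyl (2E)-4-[(1R,5R,6S)-3-[(1E,6R)-6-acetoxyhept-1-en-1-yl]-5-[(tert-butyldimethylsilyl)oxy]-6-hydroxy-4-(hydroxymethyl)-2-oxocyclohex-3-en-1-yl]-2-methylbut-2-enoate | CC(=O)O[C@H](C)CCC/C=C/C1=C(CO)[C@@H](O[Si](C)(C)C(C)(C)C)[C@@H](O)[C@@H](C/C=C(\C)C(=O)OC(C)(C)C)C1=O | intermediate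
24 | pestallic acid J, (2E)-4-[(1R,5R,6S)-3-[(1E,6R)-6-acetoxyhept-1-en-1-yl]-5,6-dihydroxy-4-(hydroxymethyl)-2-oxocyclohex-3-en-1-yl]-2-methylbut-2-enoic acid | CC(=O)O[C@H](C)CCC/C=C/C1=C(CO)[C@@H](O)[C@@H](O)[C@@H](C/C=C(\C)C(=O)O)C1=O | target

Total step count: 14.
Longest linear sequence: 10 steps from diol 1 (steps 1–6, 10, 11, 13, 14).

Steps most likely to fail

Step 3 (key step). The nitroxide may capture the primary radical before it cyclises. The allylic radical may couple at C3 or lose a hydrogen atom and aromatise, and stannyl radicals may strip the C3 bromine. The fallback sets out from 4 and separates C–C from C–O bond formation. Reductive Ueno–Stork cyclisation without nitroxide (Bu3SnH 1.1 equiv by syringe pump, AIBN, PhH, 80 °C) should deliver hydrogen to the less hindered allylic terminus C1 and give the C1-methylene cis-fused acetal (3aR,7S,7aS)-6-bromo-7-[(tert-butyldimethylsilyl)oxy]-2-ethoxy-2,3,3a,4,7,7a-hexahydro-1-benzofuran F1. Allylic oxidation of its only allylic methylene (CrO3·3,5-dimethylpyrazole, CH2Cl2, −20 °C) then comes back to the route at 7.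

Step 6. Conjugate addition of the amine at the fully substituted C3 may stall, so that iodination is slow or incomplete, and forcing may open the β-alkoxy ketone by base-induced elimination. The fallback sets out from 9 and uses addition–elimination instead. Bromine addition across C2=C3 (Br2, CH2Cl2, −78 °C) should give the dibromo ketone 5,6-dibromo-7-[(tert-butyldimethylsilyl)oxy]-2-ethoxy-6-(hydroxymethyl)hexahydro-1-benzofuran-4(2H)-one F2. Dehydrobromination in the same flask (Et3N, 0 °C) gives the α-bromo enone (3aR,7R,7aS)-5-bromo-7-[(tert-butyldimethylsilyl)oxy]-2-ethoxy-6-(hydroxymethyl)-3,3a,7,7a-tetrahydro-1-benzofuran-4(2H)-one F3. Stille coupling of F3 with 17 (Pd2(dba)3, P(2-furyl)3, CuI, NMP, 60 °C) returns to the route at 18.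

Step 1. Discrimination between the two secondary hydroxyls may be poor, bis-acetalisation may occur, and the free diene diol may aromatise or dimerise. The fallback sets out from 1 and uses a protecting-group relay. Distal-selective silylation (TESCl, imidazole, DMF, −40 °C) gives (1S,6S)-2-bromo-6-[(triethylsilyl)oxy]cyclohexa-2,4-dien-1-ol F4. Silylation of the C4 hydroxyl (TBSOTf, 2,6-lutidine, CH2Cl2, −78 °C) gives the bis-silyl ether tert-butyl{[(1S,6S)-2-bromo-6-[(triethylsilyl)oxy]cyclohexa-2,4-dien-1-yl]oxy}dimethylsilane F5. Selective removal of the triethylsilyl group (PPTS, MeOH/CH2Cl2, 0 °C) gives (1S,6S)-5-bromo-6-[(tert-butyldimethylsilyl)oxy]cyclohexa-2,4-dien-1-ol F6. Iodoacetalisation of its only free hydroxyl under the conditions of step 1 comes back to the route at 4.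

Further compounds
F1 | step 3 | (3aR,7S,7aS)-6-bromo-7-[(tert-butyldimethylsilyl)oxy]-2-ethoxy-2,3,3a,4,7,7a-hexahydro-1-benzofuran (C2 epimers) | CCOC1C[C@@H]2[C@H](O1)[C@H](O[Si](C)(C)C(C)(C)C)C(Br)=CC2
F2 | step 6 | 5,6-dibromo-7-[(tert-butyldimethylsilyl)oxy]-2-ethoxy-6-(hydroxymethyl)hexahydro-1-benzofuran-4(2H)-one (mixture at C2, C5 and C6) | CCOC1C[C@@H]2[C@H](O1)[C@H](O[Si](C)(C)C(C)(C)C)C(Br)(CO)C(Br)C2=O
F3 | step 6 | (3aR,7R,7aS)-5-bromo-7-[(tert-butyldimethylsilyl)oxy]-2-ethoxy-6-(hydroxymethyl)-3,3a,7,7a-tetrahydro-1-benzofuran-4(2H)-one (C2 epimers) | CCOC1C[C@@H]2[C@H](O1)[C@H](O[Si](C)(C)C(C)(C)C)C(CO)=C(Br)C2=O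
F4 | step 1 | (1S,6S)-2-bromo-6-[(triethylsilyl)oxy]cyclohexa-2,4-dien-1-ol | BrC1=CC=C[C@H](O[Si](CC)(CC)CC)[C@@H]1O
F5 | step 1 | tert-butyl{[(1S,6S)-2-bromo-6-[(triethylsilyl)oxy]cyclohexa-2,4-dien-1-yl]oxy}dimethylsilane | BrC1=CC=C[C@H](O[Si](CC)(CC)CC)[C@@H]1O[Si](C)(C)C(C)(C)C
F6 | step 1 | (1S,6S)-5-bromo-6-[(tert-butyldimethylsilyl)oxy]cyclohexa-2,4-dien-1-ol | BrC1=CC=C[C@H](O)[C@@H]1O[Si](C)(C)C(C)(C)C
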